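**Plan**
- The target is methyl gyrophorate, a tridepside of three orsellinate rings: A (methyl ester ring), B (middle ring) and C (terminal ring). The retrosynthesis cuts (i) the ester C–O bond between the ring C carbonyl and the 4-oxygen of ring B, (ii) the C1–C6 bond inside ring B, (iii) the ester C–O bond between the 4-oxygen of ring A and the open chain, and (iv) the C4–C5 bond of that eight-carbon chain.
- Forward: ring A is bought as methyl orsellinate. A but-2-ynoyl unit is joined to a dioxinone, and the resulting chain is delivered to the free 4-OH of ring A through an acylketene. Ring B is then closed from the chain. Ring C, made as a benzyl-protected orsellinic acid from the same starting material, is esterified onto the new 4-OH of ring B and debenzylated.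
- Enabling feature: in ring B, C1 bears the ester carbonyl to ring A, C6 bears the methyl group, and C2 and C4 bear oxygen. C1 is therefore a β-keto-ester carbon and C6 the methyl-capped end of a ynone, so joining C1 to C6 by conjugate addition gives the arene at the correct oxidation level with no dehydration.
- Stereochemistry: none arises; the target has no stereocentre, stereoaxis or configurable double bond.

Key step: step 4

Assumption: the target is achiral, so "single enantiomer" is taken to mean the single constitution shown; transient sp3 centres in non-isolated intermediates are racemic and are erased.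

**Route**

Step 1
Reactants: 1 but-2-ynoic acid
Product: 2 N-methoxy-N-methylbut-2-ynamide
Conditions: MeNH(OMe)·HCl, DCC, Et3N, CH2Cl2, 0 °C → rt
Reagents that add atoms: N,O-dimethylhydroxylamine hydrochloride, Cl.CNOC
Why: Carbodiimide amide coupling (Weinreb amide formation), in which the O-acylisourea should be intercepted by the hydroxylamine at 0 °C faster than any amine adds to the triple bond, giving a stable, storable but-2-ynoyl donor.

Step 2
Reactants: 3 2,2,6-trimethyl-4H-1,3-dioxin-4-one; 2 N-methoxy-N-methylbut-2-ynamide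
Product: 4 2,2-dimethyl-6-(2-oxopent-3-yn-1-yl)-4H-1,3-dioxin-4-one
Conditions: 3 (2 equiv), LiHMDS, THF, −78 °C; then 2, −78 → −40 °C; inverse quench into cold aq. HCl
Reagents that add atoms: none
Why: Claisen-type γ-C-acylation of the lithium dienolate of the dioxinone by a Weinreb amide, where the chelated tetrahedral adduct should persist until the cold acid quench, so over-addition and proton transfer to the product are avoided and the released hydroxylamine is protonated before it can add to the new ynone.

Step 3
Reactants: 4 2,2-dimethyl-6-(2-oxopent-3-yn-1-yl)-4H-1,3-dioxin-4-one; 5 methyl orsellinate (methyl 2,4-dihydroxy-6-methylbenzoate)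
Product: 7 methyl 4-[(3,5-dioxooct-6-ynoyl)oxy]-2-hydroxy-6-methylbenzoate, via acylketene oct-1-en-6-yne-1,3,5-trione 6 (not isolated)
Conditions: 4 (1.2 equiv) added slowly to 5 in PhMe (0.2 M), 110 °C, short reaction time; rapid filtration through silica
Reagents that add atoms: none
Why: Thermal retro-hetero-Diels–Alder loss of acetone from the dioxinone gives the acylketene, which the free 4-OH of methyl orsellinate should trap by pseudopericyclic addition, while the 2-OH is hydrogen-bonded to the ester carbonyl, flanked by it, and so stays unacylated.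

Step 4
Reactants: 7 methyl 4-[(3,5-dioxooct-6-ynoyl)oxy]-2-hydroxy-6-methylbenzoate
Product: 9 methyl 4-[(2,4-dihydroxy-6-methylbenzoyl)oxy]-2-hydroxy-6-methylbenzoate (methyl lecanorate), via diketone tautomer methyl 2-hydroxy-6-methyl-4-[(2-methyl-4,6-dioxocyclohex-2-ene-1-carbonyl)oxy]benzoate 8 (not isolated)
Conditions: Et3N (2 equiv), dry CH2Cl2 (0.02 M), 0 °C → rt; aq. citric acid work-up
Reagents that add atoms: none
Why: Proposed new method: triethylamine enolises the β-keto ester, and chain carbon C2 (between the aryl ester and the C3 ketone) adds to the methyl-bearing alkyne carbon C7 of the ynone in an intramolecular Michael reaction, after which protonation at C6 gives dione 8 and two keto–enol shifts give the resorcylate ring with no loss of water. The closest known reaction types are the amine-mediated C2-to-C7 aldol aromatisation of 3,5,7-triketo esters, which uses the same nucleophile under the same conditions, and base-promoted 6-endo-dig conjugate carbocyclisations of active-methylene carbons onto tethered ynones that end in phenols. The one ring closes in the 6-endo-dig mode with the enolate double bond inside the forming ring, and no stereocentre is created. The step needs carbon rather than oxygen attack at C7, since the C3 enol oxygen can close a ring of the same size to a 4-pyranone; basic, aprotic conditions free of π-acid should favour the soft, doubly activated carbon, just as triketides give pyranones under acid but resorcylates under base, and aromatisation makes the carbon pathway irreversible. The aryl β-keto ester must also survive, which the dry, non-nucleophilic medium should secure because any E1cB loss of the aryloxide is reversible there.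

Step 5
Reactants: 5 methyl orsellinate
Product: 10 methyl 2,4-bis(benzyloxy)-6-methylbenzoate
Conditions: BnBr, K2CO3, DMF, 60 °C
Reagents that add atoms: benzyl bromide, BrCc1ccccc1
Why: Williamson etherification, in which excess bromide in warm DMF should alkylate the hydrogen-bonded 2-OH as well as the free 4-OH.

Step 6
Reactants: 10 methyl 2,4-bis(benzyloxy)-6-methylbenzoate
Product: 11 2,4-bis(benzyloxy)-6-methylbenzoic acid
Conditions: KOH, DMSO/H2O, 90 °C; then aq. HCl
Reagents that add atoms: potassium hydroxide, [K+].[OH-]
Why: Saponification of a di-ortho-substituted benzoate, for which poorly solvated hydroxide in aqueous DMSO is the standard remedy, with the benzyl ethers inert to base.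

Step 7
Reactants: 9 methyl 4-[(2,4-dihydroxy-6-methylbenzoyl)oxy]-2-hydroxy-6-methylbenzoate; 11 2,4-bis(benzyloxy)-6-methylbenzoic acid
Product: 13 methyl 4-({4-[(2,4-bis(benzyloxy)-6-methylbenzoyl)oxy]-2-hydroxy-6-methylbenzoyl}oxy)-2-hydroxy-6-methylbenzoate, via 2,4-bis(benzyloxy)-6-methylbenzoyl chloride 12 (not isolated)
Conditions: 11, (COCl)2, cat. DMF, CH2Cl2, 0 °C → rt, evaporate; then 9, Et3N, cat. DMAP, CH2Cl2, 0 °C → rt
Reagents that add atoms: none
Why: Acid chloride formation (Vilsmeier-type activation) followed by DMAP-catalysed O-acylation, which should occur only at the 4-OH of ring B because it is the most acidic phenol and the only one not hydrogen-bonded to an ortho ester carbonyl, as in classical depside couplings.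

Step 8
Reactants: 13 methyl 4-({4-[(2,4-bis(benzyloxy)-6-methylbenzoyl)oxy]-2-hydroxy-6-methylbenzoyl}oxy)-2-hydroxy-6-methylbenzoate
Product: 14 methyl 4-({4-[(2,4-dihydroxy-6-methylbenzoyl)oxy]-2-hydroxy-6-methylbenzoyl}oxy)-2-hydroxy-6-methylbenzoate (methyl gyrophorate, CNP0212402.0)
Conditions: H2 (1 atm), 10% Pd/C, EtOAc, rt
Reagents that add atoms: none
Why: Catalytic hydrogenolysis of the two benzyl ethers, which should leave the aryl and methyl esters untouched, with aprotic ethyl acetate chosen to exclude transesterification of the depside links.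

**Compound list**
1 | but-2-ynoic acid | CC#CC(=O)O | starting material
2 | N-methoxy-N-methylbut-2-ynamide | CC#CC(=O)N(C)OC | intermediate
3 | 2,2,6-trimethyl-4H-1,3-dioxin-4-one | CC1=CC(=O)OC(C)(C)O1 | starting material
4 | 2,2-dimethyl-6-(2-oxopent-3-yn-1-yl)-4H-1,3-dioxin-4-one | CC#CC(=O)CC1=CC(=O)OC(C)(C)O1 | intermediate
5 | methyl orsellinate (methyl 2,4-dihydroxy-6-methylbenzoate) | COC(=O)c1c(C)cc(O)cc1O | starting material
6 | acylketene oct-1-en-6-yne-1,3,5-trione (not isolated) | CC#CC(=O)CC(=O)C=C=O | intermediate
7 | methyl 4-[(3,5-dioxooct-6-ynoyl)oxy]-2-hydroxy-6-methylbenzoate | COC(=O)c1c(C)cc(OC(=O)CC(=O)CC(=O)C#CC)cc1O | intermediate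
8 | methyl 2-hydroxy-6-methyl-4-[(2-methyl-4,6-dioxocyclohex-2-ene-1-carbonyl)oxy]benzoate (racemic, not isolated) | COC(=O)c1c(C)cc(OC(=O)C2C(C)=CC(=O)CC2=O)cc1O | intermediate
9 | methyl 4-[(2,4-dihydroxy-6-methylbenzoyl)oxy]-2-hydroxy-6-methylbenzoate (methyl lecanorate) | COC(=O)c1c(C)cc(OC(=O)c2c(C)cc(O)cc2O)cc1O | intermediate
10 | methyl 2,4-bis(benzyloxy)-6-methylbenzoate | COC(=O)c1c(C)cc(OCc2ccccc2)cc1OCc1ccccc1 | intermediate
11 | 2,4-bis(benzyloxy)-6-methylbenzoic acid | OC(=O)c1c(C)cc(OCc2ccccc2)cc1OCc1ccccc1 | intermediate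
12 | 2,4-bis(benzyloxy)-6-methylbenzoyl chloride (not isolated) | ClC(=O)c1c(C)cc(OCc2ccccc2)cc1OCc1ccccc1 | intermediate
13 | methyl 4-({4-[(2,4-bis(benzyloxy)-6-methylbenzoyl)oxy]-2-hydroxy-6-methylbenzoyl}oxy)-2-hydroxy-6-methylbenzoate | COC(=O)c1c(C)cc(OC(=O)c2c(C)cc(OC(=O)c3c(C)cc(OCc4ccccc4)cc3OCc3ccccc3)cc2O)cc1O | intermediate
14 | methyl 4-({4-[(2,4-dihydroxy-6-methylbenzoyl)oxy]-2-hydroxy-6-methylbenzoyl}oxy)-2-hydroxy-6-methylbenzoate (methyl gyrophorate) | COC(=O)c1c(C)cc(OC(=O)c2c(C)cc(OC(=O)c3c(C)cc(O)cc3O)cc2O)cc1O | target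

**Step count and risks**
Total steps: 8. Longest linear sequence: 6 steps (steps 1, 2, 3, 4, 7, 8, from but-2-ynoic acid); the ring C branch (steps 5 and 6) joins at step 7.

Steps most likely to fail:

1. Step 4 (Proposed new method). The closure may run through the C3 enol oxygen instead of carbon, giving a pyranone ring, or the enolate may shed the aryloxide before it cyclises. The fallback uses only known chemistry: it keeps the same C2–C7 bond but closes it as an aldol condensation on a triketide. It sets out from 3 (with 5) and comes back at 9. The lithium dienolate of 3 would be acetylated with acetyl chloride to give 2,2-dimethyl-6-(2-oxopropyl)-4H-1,3-dioxin-4-one F1. Its dianion (LDA, 2 equiv) would be acetylated at the terminal methyl with N-methoxy-N-methylacetamide to give 6-(2,4-dioxopentyl)-2,2-dimethyl-4H-1,3-dioxin-4-one F2. Heating F2 with 5 in toluene should release the acylketene oct-1-ene-1,3,5,7-tetrone F3, which the 4-OH of 5 would trap as methyl 2-hydroxy-6-methyl-4-[(3,5,7-trioxooctanoyl)oxy]benzoate F4; step 3 will already have shown whether 5 traps such ketenes. Triethylamine in dichloromethane should then bring about the C2-to-C7 aldol addition to methyl 2-hydroxy-4-[(2-hydroxy-2-methyl-4,6-dioxocyclohexane-1-carbonyl)oxy]-6-methylbenzoate F5, and mild acid should dehydrate and aromatise it to 9.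

2. Step 3. The acylketene may be captured internally by the C5 enol oxygen faster than the phenol adds, and the ynone may not tolerate prolonged heating with a phenol. The fallback carries C5 at the alcohol oxidation level through the thermolysis, so neither an enolisable C5 ketone nor a ynone is present when the ketene is generated. It sets out from 3, also bypasses step 2, and comes back at 7.
   - Vinylogous aldol addition of the lithium dienolate of 3 to but-2-ynal should give racemic 6-(2-hydroxypent-3-yn-1-yl)-2,2-dimethyl-4H-1,3-dioxin-4-one F6.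
   - Silylation (TBSCl, imidazole) would give 6-{2-[(tert-butyldimethylsilyl)oxy]pent-3-yn-1-yl}-2,2-dimethyl-4H-1,3-dioxin-4-one F7.
   - Thermolysis of F7 with 5 in toluene should pass through the acylketene 5-[(tert-butyldimethylsilyl)oxy]oct-1-en-6-yne-1,3-dione F8 to methyl 4-({5-[(tert-butyldimethylsilyl)oxy]-3-oxooct-6-ynoyl}oxy)-2-hydroxy-6-methylbenzoate F9.
   - HF·pyridine would free methyl 2-hydroxy-4-[(5-hydroxy-3-oxooct-6-ynoyl)oxy]-6-methylbenzoate F10.
   - Dess–Martin oxidation of the propargylic alcohol would give 7 and erase the racemic centre.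

3. Step 7. Acylation may not stop at the single free hydroxyl, the base may induce migration or cleavage of the existing depside ester, or the hindered acyl chloride may react too slowly. The fallback builds ring C on the substrate instead of attaching it preformed, using neutral acylation and no protecting groups. It sets out from 9 (with 4), comes back at 14, and makes steps 5, 6 and 8 unnecessary; it relies on step 4 having worked on 7. Heating 4 with 9 in toluene should regenerate acylketene 6, which the only non-hydrogen-bonded hydroxyl of 9 would trap as methyl 4-({4-[(3,5-dioxooct-6-ynoyl)oxy]-2-hydroxy-6-methylbenzoyl}oxy)-2-hydroxy-6-methylbenzoate F11. Triethylamine in dichloromethane, as in step 4, should then cyclise it through the tautomer methyl 2-hydroxy-4-({2-hydroxy-6-methyl-4-[(2-methyl-4,6-dioxocyclohex-2-ene-1-carbonyl)oxy]benzoyl}oxy)-6-methylbenzoate F12 to 14.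

**Further compounds**
F1 | step 4 | 2,2-dimethyl-6-(2-oxopropyl)-4H-1,3-dioxin-4-one | CC(=O)CC1=CC(=O)OC(C)(C)O1
F2 | step 4 | 6-(2,4-dioxopentyl)-2,2-dimethyl-4H-1,3-dioxin-4-one | CC(=O)CC(=O)CC1=CC(=O)OC(C)(C)O1
F3 | step 4 | oct-1-ene-1,3,5,7-tetrone | CC(=O)CC(=O)CC(=O)C=C=O
F4 | step 4 | methyl 2-hydroxy-6-methyl-4-[(3,5,7-trioxooctanoyl)oxy]benzoate | COC(=O)c1c(C)cc(OC(=O)CC(=O)CC(=O)CC(C)=O)cc1O
F5 | step 4 | methyl 2-hydroxy-4-[(2-hydroxy-2-methyl-4,6-dioxocyclohexane-1-carbonyl)oxy]-6-methylbenzoate (stereoisomer mixture) | COC(=O)c1c(C)cc(OC(=O)C2C(=O)CC(=O)CC2(C)O)cc1O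
F6 | step 3 | 6-(2-hydroxypent-3-yn-1-yl)-2,2-dimethyl-4H-1,3-dioxin-4-one (racemic) | CC#CC(O)CC1=CC(=O)OC(C)(C)O1
F7 | step 3 | 6-{2-[(tert-butyldimethylsilyl)oxy]pent-3-yn-1-yl}-2,2-dimethyl-4H-1,3-dioxin-4-one (racemic) | CC#CC(CC1=CC(=O)OC(C)(C)O1)O[Si](C)(C)C(C)(C)C
F8 | step 3 | 5-[(tert-butyldimethylsilyl)oxy]oct-1-en-6-yne-1,3-dione (racemic) | CC#CC(CC(=O)C=C=O)O[Si](C)(C)C(C)(C)C
F9 | step 3 | methyl 4-({5-[(tert-butyldimethylsilyl)oxy]-3-oxooct-6-ynoyl}oxy)-2-hydroxy-6-methylbenzoate (racemic) | COC(=O)c1c(C)cc(OC(=O)CC(=O)CC(O[Si](C)(C)C(C)(C)C)C#CC)cc1O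
F10 | step 3 | methyl 2-hydroxy-4-[(5-hydroxy-3-oxooct-6-ynoyl)oxy]-6-methylbenzoate (racemic) | COC(=O)c1c(C)cc(OC(=O)CC(=O)CC(O)C#CC)cc1O
F11 | step 7 | methyl 4-({4-[(3,5-dioxooct-6-ynoyl)oxy]-2-hydroxy-6-methylbenzoyl}oxy)-2-hydroxy-6-methylbenzoate | COC(=O)c1c(C)cc(OC(=O)c2c(C)cc(OC(=O)CC(=O)CC(=O)C#CC)cc2O)cc1O
F12 | step 7 | methyl 2-hydroxy-4-({2-hydroxy-6-methyl-4-[(2-methyl-4,6-dioxocyclohex-2-ene-1-carbonyl)oxy]benzoyl}oxy)-6-methylbenzoate (racemic) | COC(=O)c1c(C)cc(OC(=O)c2c(C)cc(OC(=O)C3C(C)=CC(=O)CC3=O)cc2O)cc1O
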